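**Retrosynthetic overview**
- The target is quercetin whose 3',4'-catechol carries a trans-(2R,3R)-2-guaiacyl-3-hydroxymethyl-1,4-dioxane ring. Flavonol rings A, C and B are bought intact as quercetin, so the dioxane ring is the only ring built, and it is built last.
- Dioxane ring closure: the C7'–O4' bond is made by acid-mediated etherification after debenzylation. Thermodynamic control places the aryl group trans to the fixed C8' centre.
- C8'–O3' bond: Mitsunobu inversion of an (S)-α-hydroxy ketone with the free 3'-OH of 3,7,4'-tri-O-benzylquercetin.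
- Key C–C bond C7'–C8': an enantioselective carbene-catalysed cross-benzoin. The Breslow intermediate (acyl anion) of O-benzylvanillin adds to benzyloxyacetaldehyde and sets the only stereocentre that is carried through.
- Order: C–C coupling, aryl ether, ketone reduction, then debenzylation with dioxane ring closure.

Assumption: quercetin (a bulk commercial flavonol) counts as a cheap commercial starting material, and the drawn isomer is trans-(2R,3R) (2,3-dehydroisosilybin A); C7', C8' and C9' denote the benzylic, oxygenated methine and hydroxymethyl carbons of the C6–C3 unit, and 3'/4' the catechol oxygens of quercetin.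

**Route**

Step 1
Reactants: 1 4-(benzyloxy)-3-methoxybenzaldehyde (O-benzylvanillin); 2 2-(benzyloxy)acetaldehyde
Product: 3 (2S)-3-(benzyloxy)-1-[4-(benzyloxy)-3-methoxyphenyl]-2-hydroxypropan-1-one
Conditions: 1 (1.5 equiv), 5-[hydroxy(diphenyl)methyl]-2-(pentafluorophenyl)-6,7-dihydro-5H-pyrrolo[2,1-c][1,2,4]triazol-2-ium tetrafluoroborate (10 mol %; the antipode that gives (S)-3, chosen in a pilot run by chiral HPLC), Rb2CO3 (10 mol %), THF, 0 °C; 2 added by syringe pump over 8 h
Reagents that add atoms: none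
Why: Proposed new method: enantioselective NHC cross-benzoin (acyl-anion umpolung), in which the carbene adds to aryl aldehyde 1 and proton transfer gives the Breslow intermediate, an acyl anion equivalent that joins two normally electrophilic carbonyl carbons by attacking 2; 1 is a poor acceptor (p-alkoxy), so its homo-benzoin is slow and reversible, whereas the α-alkoxy aldehyde 2, kept at low concentration by slow addition, is the best electrophile present, and the catalyst carbinol hydrogen-bonds and orients the acceptor C=O so that one enantioface is attacked, setting C-2 as S; the closest known reaction types are the chiral-triazolium asymmetric benzoin condensation and thiazolium or thiamine cross-acyloin couplings with an aromatic aldehyde as acyl donor and an aliphatic aldehyde as acceptor.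

Step 2
Reactants: 4 quercetin (3,3',4',5,7-pentahydroxyflavone)
Product: 5 3,7,4'-tri-O-benzylquercetin (3,7-bis(benzyloxy)-2-[4-(benzyloxy)-3-hydroxyphenyl]-5-hydroxy-4H-chromen-4-one)
Conditions: BnBr (3.2 equiv), K2CO3 (3.5 equiv), DMF, 0 °C → rt
Reagents that add atoms: benzyl bromide, BrCc1ccccc1
Why: Williamson etherification under acidity control, since the 7-, 4'- and 3-hydroxyls are the most acidic and react first while the chelated 5-OH and the 3'-OH stay free; no stereocentre is involved.

Step 3
Reactants: 3 (2S)-3-(benzyloxy)-1-[4-(benzyloxy)-3-methoxyphenyl]-2-hydroxypropan-1-one; 5 3,7,4'-tri-O-benzylquercetin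
Product: 6 (2R)-3-(benzyloxy)-1-[4-(benzyloxy)-3-methoxyphenyl]-2-{2-(benzyloxy)-5-[3,7-bis(benzyloxy)-5-hydroxy-4-oxo-4H-chromen-2-yl]phenoxy}propan-1-one
Conditions: PPh3 (1.5 equiv), diisopropyl azodicarboxylate (DIAD, 1.5 equiv), THF, 0 °C → rt
Reagents that add atoms: none
Why: Mitsunobu reaction, in which the 3'-phenol (the 5-OH is hydrogen-bonded to C4=O and inert) displaces the α-keto alkoxyphosphonium by SN2 with inversion, turning the (S)-carbinol into the (R)-aryl ether that becomes C-3 of the benzodioxane.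

Step 4
Reactants: 6 the (2R)-α-aryloxy ketone
Product: 7 (1RS,2R)-3-(benzyloxy)-1-[4-(benzyloxy)-3-methoxyphenyl]-2-{2-(benzyloxy)-5-[3,7-bis(benzyloxy)-5-hydroxy-4-oxo-4H-chromen-2-yl]phenoxy}propan-1-ol (mixture of C-1 epimers)
Conditions: NaBH4 (1.0 equiv), THF–MeOH (4:1), −20 → 0 °C
Reagents that add atoms: none
Why: Chemoselective borohydride reduction of the aryl ketone (the vinylogous-ester C4=O of the chelated flavonol is not attacked at low temperature), fast enough to outrun enolisation at C-2; the new carbinol centre is left uncontrolled because it is ionised and reset in step 5.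

Step 5
Reactants: 7 the (1RS,2R)-alcohol
Product: 9 2,3-dehydroisosilybin A (the target), via debenzylated polyol 8 (not isolated)
Conditions: H2 (1 atm), 10% Pd/C, THF–MeOH, rt; filter, concentrate; then TsOH·H2O (0.2 equiv), 1,4-dioxane (0.01 M), 60 °C
Reagents that add atoms: none
Why: Hydrogenolysis of the five benzyl ethers (the benzylic secondary alcohol and the flavonol C2=C3 survive neutral Pd/C) followed by acid-catalysed intramolecular etherification, in which the p-hydroxybenzylic alcohol ionises to a quinone-methide-type cation that the 4'-OH traps reversibly in a six-membered ring, so thermodynamic control gives the diequatorial trans ring and sets C-2 as R relative to the fixed (R)-C-3.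

**Compound list**

1 | 4-(benzyloxy)-3-methoxybenzaldehyde | COc1cc(C=O)ccc1OCc1ccccc1 | starting material
2 | 2-(benzyloxy)acetaldehyde | O=CCOCc1ccccc1 | starting material
3 | (2S)-3-(benzyloxy)-1-[4-(benzyloxy)-3-methoxyphenyl]-2-hydroxypropan-1-one | COc1cc(C(=O)[C@@H](O)COCc2ccccc2)ccc1OCc1ccccc1 | intermediate
4 | quercetin | O=c1c(O)c(-c2ccc(O)c(O)c2)oc2cc(O)cc(O)c12 | starting material
5 | 3,7-bis(benzyloxy)-2-[4-(benzyloxy)-3-hydroxyphenyl]-5-hydroxy-4H-chromen-4-one | O=c1c(OCc2ccccc2)c(-c2ccc(OCc3ccccc3)c(O)c2)oc2cc(OCc3ccccc3)cc(O)c12 | intermediate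
6 | (2R)-3-(benzyloxy)-1-[4-(benzyloxy)-3-methoxyphenyl]-2-{2-(benzyloxy)-5-[3,7-bis(benzyloxy)-5-hydroxy-4-oxo-4H-chromen-2-yl]phenoxy}propan-1-one | COc1cc(C(=O)[C@@H](COCc2ccccc2)Oc2cc(-c3oc4cc(OCc5ccccc5)cc(O)c4c(=O)c3OCc3ccccc3)ccc2OCc2ccccc2)ccc1OCc1ccccc1 | intermediate
7 | (1RS,2R)-3-(benzyloxy)-1-[4-(benzyloxy)-3-methoxyphenyl]-2-{2-(benzyloxy)-5-[3,7-bis(benzyloxy)-5-hydroxy-4-oxo-4H-chromen-2-yl]phenoxy}propan-1-ol, C-1 epimer mixture | COc1cc(C(O)[C@@H](COCc2ccccc2)Oc2cc(-c3oc4cc(OCc5ccccc5)cc(O)c4c(=O)c3OCc3ccccc3)ccc2OCc2ccccc2)ccc1OCc1ccccc1 | intermediate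
8 | 2-(3-{[(1RS,2R)-1,3-dihydroxy-1-(4-hydroxy-3-methoxyphenyl)propan-2-yl]oxy}-4-hydroxyphenyl)-3,5,7-trihydroxy-4H-chromen-4-one, C-1 epimer mixture | COc1cc(C(O)[C@@H](CO)Oc2cc(-c3oc4cc(O)cc(O)c4c(=O)c3O)ccc2O)ccc1O | intermediate
9 | 2-[(2R,3R)-2-(4-hydroxy-3-methoxyphenyl)-3-(hydroxymethyl)-2,3-dihydro-1,4-benzodioxin-6-yl]-3,5,7-trihydroxy-4H-chromen-4-one (2,3-dehydroisosilybin A) | COc1cc([C@H]2Oc3ccc(-c4oc5cc(O)cc(O)c5c(=O)c4O)cc3O[C@@H]2CO)ccc1O | target

**Step count and risk**

Total step count: 5. Step 5 is one telescoped operation of hydrogenolysis and ring closure; counted separately the total is 6.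
Longest linear sequence: 4 steps (1 → 3 → 6 → 7 → 9; the quercetin branch is equally long).

The three steps most likely to fail:

Step 1. The asymmetric cross-benzoin is unprecedented for this aldehyde pair. It may give self-coupling of 2, the regioisomeric ketol or low ee. The fallback sets out from 1 and 2 and uses an enzyme with the same acyl-anion logic. Benzaldehyde lyase (thiamine diphosphate, MgSO4, phosphate buffer pH 8 with 20% DMSO, 30 °C) takes the aromatic aldehyde as donor and the aliphatic one as acceptor, but with R sense, and gives (2R)-3-(benzyloxy)-1-[4-(benzyloxy)-3-methoxyphenyl]-2-hydroxypropan-1-one F1. Mitsunobu inversion with formic acid (PPh3, DIAD, THF, 0 °C) gives (2S)-3-(benzyloxy)-1-[4-(benzyloxy)-3-methoxyphenyl]-1-oxopropan-2-yl formate F2. Methanolysis (MeOH, catalytic NaHCO3, 0 °C) returns to the route at 3.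

Step 3. The Mitsunobu coupling of an α-hydroxy ketone with a hindered, weakly acidic phenol may be slow, eliminate towards C9' or erode the ee. The fallback sets out from 3 and replaces the redox condensation by sulfonate activation and displacement. 4-Nitrobenzenesulfonyl chloride, Et3N and catalytic DMAP in CH2Cl2 at −20 °C give, with retention, (2S)-3-(benzyloxy)-1-[4-(benzyloxy)-3-methoxyphenyl]-1-oxopropan-2-yl 4-nitrobenzenesulfonate F3. The cesium 3'-phenoxide of 5 (Cs2CO3, MeCN, 0 °C) displaces it by SN2 with inversion, and the route is rejoined at 6.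

Step 5. The acid stage may give C-alkylation of the phloroglucinol ring, enol-ether formation at C8' or an unfavourable cis/trans ratio. The fallback sets out from 8 (crude after hydrogenolysis) and closes the ring through a neutral quinone methide, the biomimetic mode. Me3SiBr in CH2Cl2–MeCN at 0 °C converts the p-hydroxybenzylic alcohol into 2-(3-{[(1RS,2R)-1-bromo-3-hydroxy-1-(4-hydroxy-3-methoxyphenyl)propan-2-yl]oxy}-4-hydroxyphenyl)-3,5,7-trihydroxy-4H-chromen-4-one F4. Aqueous NaHCO3 eliminates HBr to 2-(3-{[(2S)-1-hydroxy-3-(3-methoxy-4-oxocyclohexa-2,5-dien-1-ylidene)propan-2-yl]oxy}-4-hydroxyphenyl)-3,5,7-trihydroxy-4H-chromen-4-one F5 (S only through a change of CIP ranking; the spatial arrangement is that of 8). Intramolecular 1,6-addition of the neighbouring 4'-OH then gives the benzodioxane, and the route is rejoined at 9.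

**Further compounds**

F1 | step 1 | (2R)-3-(benzyloxy)-1-[4-(benzyloxy)-3-methoxyphenyl]-2-hydroxypropan-1-one | COc1cc(C(=O)[C@H](O)COCc2ccccc2)ccc1OCc1ccccc1
F2 | step 1 | (2S)-3-(benzyloxy)-1-[4-(benzyloxy)-3-methoxyphenyl]-1-oxopropan-2-yl formate | COc1cc(C(=O)[C@@H](OC=O)COCc2ccccc2)ccc1OCc1ccccc1
F3 | step 3 | (2S)-3-(benzyloxy)-1-[4-(benzyloxy)-3-methoxyphenyl]-1-oxopropan-2-yl 4-nitrobenzenesulfonate | COc1cc(C(=O)[C@@H](OS(=O)(=O)c2ccc(cc2)[N+](=O)[O-])COCc2ccccc2)ccc1OCc1ccccc1
F4 | step 5 | 2-(3-{[(1RS,2R)-1-bromo-3-hydroxy-1-(4-hydroxy-3-methoxyphenyl)propan-2-yl]oxy}-4-hydroxyphenyl)-3,5,7-trihydroxy-4H-chromen-4-one | COc1cc(C(Br)[C@@H](CO)Oc2cc(-c3oc4cc(O)cc(O)c4c(=O)c3O)ccc2O)ccc1O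
F5 | step 5 | 2-(3-{[(2S)-1-hydroxy-3-(3-methoxy-4-oxocyclohexa-2,5-dien-1-ylidene)propan-2-yl]oxy}-4-hydroxyphenyl)-3,5,7-trihydroxy-4H-chromen-4-one | COC1=CC(=C[C@@H](CO)Oc2cc(-c3oc4cc(O)cc(O)c4c(=O)c3O)ccc2O)C=CC1=O
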